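Cedar, the run with both charges in at the start, shows what to watch: the starting material left once it stops falling.

| flask | starting material | partner | remark | time |
|---|---|---|---|---|
| cedar | 0.050 M | 0.045 M | run made earlier |  |
| oak | 0.034 M | 0.045 M | run made earlier |  |
| ash | 0.075 M | 0.045 M | run made earlier |  |
| larch | 0.050 M | 0.068 M | run made earlier |  |
| alpha | 0.050 M | 0.0450 M (fed, over 80 min) | all else is in the flask from the start; the feed brings no volume worth counting | 2.0 h |
| theta | 0.050 M (fed, over 20 min) | 0.0450 M | all else is in the flask from the start; the feed brings no volume worth counting | 2.0 h |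
| delta | 0.050 M (fed, over 80 min) | 0.0450 M | all else is in the flask from the start; the feed brings no volume worth counting | 2.0 h |
| gamma | 0.050 M | 0.0450 M | everything together at the start | 2.0 h |

| run | time / min | triple product / % | bis adduct / % | starting material / % |
|---|---|---|---|---|
| cedar | 6.00 | 0.3 | 1.9 | 87.6 |
| cedar | 8.00 | 0.4 | 2.9 | 84.7 |
| cedar | 12.0 | 0.6 | 3.2 | 82.0 |
| cedar | 20.0 | 1.1 | 5.7 | 77.9 |
| cedar | 30.0 | 1.1 | 6.5 | 75.2 |
| cedar | 50.0 | 0.9 | 7.2 | 72.7 |
| cedar | 80.0 | 1.4 | 7.7 | 72.6 |
| oak | 15.0 | 0.9 | 4.3 | 78.8 |
| oak | 30.0 | 1.1 | 7.0 | 72.8 |
| oak | 40.0 | 1.7 | 7.2 | 71.0 |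
| oak | 60.0 | 0.8 | 8.9 | 68.9 |
| oak | 80.0 | 2.1 | 9.8 | 68.0 |
| oak | 90.0 | 1.5 | 9.3 | 67.7 |
| ash | 8.00 | 0.6 | 2.3 | 85.9 |
| ash | 12.0 | 0.2 | 2.7 | 83.1 |
| ash | 20.0 | 0.7 | 3.8 | 80.3 |
| ash | 25.0 | 0.4 | 5.0 | 78.7 |
| ash | 40.0 | 0.8 | 4.6 | 77.2 |
| ash | 60.0 | 0.7 | 4.8 | 76.8 |
| ash | 90.0 | 1.0 | 6.1 | 76.5 |
| larch | 20.0 | 1.1 | 7.2 | 72.6 |
| larch | 40.0 | 1.8 | 8.9 | 69.2 |
| larch | 60.0 | 1.8 | 9.7 | 67.5 |
| larch | 80.0 | 2.2 | 9.9 | 67.2 |
| larch | 90.0 | 1.8 | 9.9 | 66.9 |

(standard deviation of a reading: 0.3 percentage points)

- amounts and yields of triple product count idle adduct too
- steps under discussion: 2 partner -> self-condensation product; partner + bis adduct -> triple product; partner + mono adduct -> bis adduct; partner + triple product <-> idle adduct; starting material + partner -> mono adduct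

1. the flask that comes out highest in share of triple product in triple product plus bis adduct, or "all alike" when all lie within 1.5 percentage points (alpha / theta / delta / gamma / all alike)
2. share of triple product in triple product plus bis adduct at the end, alpha
3. share of triple product in triple product plus bis adduct at the end, theta
4. share of triple product in triple product plus bis adduct at the end, delta
5. share of triple product in triple product plus bis adduct at the end, gamma

1. Exposure is the logarithm of starting material charged over starting material left. Starting material falls pseudo-first-order at the partner level of the moment, and the steps to bis adduct and triple product run on that same level. So, at small exposure with the starting material in from the start, bis adduct grows as the square of exposure, triple product as the cube, and the ratio of triple product to bis adduct in proportion. The last two readings give ratio per exposure as 0.483 in cedar, 0.486 in oak, 0.587 in ash and 0.505 in larch. Their mean, 0.515, is the climb: triple over bis per unit of exposure. The share is then ratio over one plus ratio.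

2. Gamma repeats cedar's charges, so its exposure is read as 0.320, and its share as 14.1%.

3. Cedar's adducts hold 0.0186 M of partner, or 0.0581 M per unit of exposure. The remainder of the charge is put down to self-condensation, 1.43 per partner captured.

4. With starting material and adducts held, that loss ratio scales with partner level. Taking cedar's weighted level as 0.0225 M gives 63.4 /M.

5. Cedar's first reading, with the level taken as the full charge, gives a capture constant of 0.132 over 6.00 min and 0.045 M, or 0.490 /M/min. Feed balancing loss puts alpha's partner at 0.0115 M, its exposure at 0.449 and its share at 18.8%.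

6. The weak link is that full charge. Partner spent during those minutes lowers the mean level to 0.0331 M, which raises the constant to 0.667 /M/min. Alpha's level becomes 0.00919 M, its exposure 0.490 and its share 20.2%.

The climb gives no number for theta or delta, whose starting material arrives over time. The forecast, reckoned separately, names alpha and gives 24% for alpha, 15% for theta, 19% for delta and 15% for gamma, with delta's figure resting on “early material seeing the most partner”. Its alpha stands above the 20.2% reckoned here.

The flasks give 21.9% in alpha, 12.0% in theta, 13.5% in delta and 14.8% in gamma, so alpha stands highest, and delta lies below the forecast's 19%.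

    2 partner → self-condensation product (k = 0.0290 /M/s)
    partner + bis adduct → triple product (k = 0.0180 /M/s)
    partner + mono adduct → bis adduct (k = 0.0300 /M/s)
    partner + triple product ⇌ idle adduct, settled at all times (K = 14.0 /M)
    starting material + partner → mono adduct (k = 0.0130 /M/s)

Alpha holds 60.9% of its starting material after 2.00 h. That is an exposure of 0.495, and the climb turns it into a share of 20.3%. Gamma holds 71.9%, an exposure of 0.330, and the climb gives 14.5% against its 14.8%.

(The runs were computed from invented constants.)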